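Take equal amounts of the two substrates as the zero of the scale, and ask how far the single-handed catalyst moves the product from that zero.

| setting | south-east | west | south | flask |
|---|---|---|---|---|
| left-handed substrate | 0.42 M | 0.42 M | 0.84 M | 0.42 M |
| right-handed substrate | 0.42 M | 0.42 M | 0.84 M | 0.42 M |
| gas | 35 mM (held) | 35 mM (held) | 35 mM (held) | 35 mM (held) |
| free catalyst | 2.1 mM | 8.4 mM | 4.2 mM | 4.2 mM |
| remark | run made earlier | run made earlier | run made earlier |  |
| time |  |  |  | 3.0 h |

| run | time / h | left-handed substrate / % | right-handed substrate / % |
|---|---|---|---|
| south-east | 0.200 | 47.1 | 48.5 |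
| south-east | 0.333 | 44.7 | 47.0 |
| south-east | 0.500 | 42.6 | 46.7 |
| south-east | 0.833 | 38.1 | 44.1 |
| south-east | 1.33 | 31.6 | 39.8 |
| south-east | 2.50 | 18.4 | 28.5 |
| west | 0.200 | 46.4 | 48.8 |
| west | 0.333 | 45.2 | 47.2 |
| west | 0.500 | 42.1 | 46.5 |
| west | 0.833 | 37.2 | 43.4 |
| west | 1.33 | 30.5 | 38.6 |
| west | 2.50 | 15.4 | 26.9 |
| south | 0.200 | 48.4 | 49.1 |
| south | 0.333 | 47.6 | 49.3 |
| south | 0.667 | 45.2 | 47.6 |
| south | 1.33 | 39.9 | 44.8 |
| south | 2.50 | 32.1 | 38.9 |

(scatter of a reading: 0.3 percentage points)

- free catalyst is single-handed; left-handed substrate and right-handed substrate are mirror images of each other, charged as a racemate, each of them at the stated concentration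
- what was read earlier has a scatter of 0.3 percentage points, one standard deviation
- at the start none of the gas is in solution
- an excess is the difference of the two amounts in percent of their sum
- an excess is below zero if the other one leads

- part of the left-handed substrate and right-handed substrate charged together that has reacted at 3.0 h
- excess of left-handed product over right-handed product in the product at 3.0 h
- excess of right-handed substrate over left-handed substrate among what is left of the two at 3.0 h

How much faster does the left-handed substrate go? The south-east and west runs have half and twice the flask's catalyst, so I pool them. At 0.500 h the logarithms of the two fractions left stand in the ratio 2.36, a reading: this is the selectivity factor, how many times faster the left-handed substrate reacts at equal amounts.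

What excess does the product being made at one moment carry? Multiply that factor by the left-handed to right-handed ratio then present; this fresh excess is that product less one, over it plus one. At the start it is 40.4%.

Does it last? The pooled ratio falls to 0.792 at 1.33 h and 0.610 at 2.50 h, so the fresh excess falls to 30.3% and 18.0%.

The south-east run loses substrate about as fast after 0.833 h as before it, so I average over time. Simpson's rule gives 29.9% up to 2.50 h. Counting the remaining time to 3.0 h at 18.0%, I expect 27.9%.

The forecast gives 66%, 17.5% and 34%, and says of the substrate gap: “suggesting some erosion with time”. My product excess is higher than its figure.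

The flask gives 66.4%, 28.0% and 31.5%.

    reagent + free catalyst + left-handed substrate → free catalyst + left-handed product (k = 62000 M⁻² h⁻¹)
    reagent + free catalyst → spent catalyst (k = 3.20 M⁻¹ h⁻¹)
    left-handed substrate ⇌ right-handed substrate (k = 0.170 h⁻¹)
    gas ⇌ reagent, rate k4*(csat - [reagent]) (kL = 5.70 h⁻¹)
    reagent + free catalyst + right-handed substrate → free catalyst + right-handed product (k = 26000 M⁻² h⁻¹)

At 3.00 h the flask's left-handed product leads by 19 percentage points, while the right-handed substrate leads by 11 points. With 23% and 44% of their charges left, the flask's fresh excess has reached 10.2%. The neighbouring flask, with 0.0011 M of free catalyst, keeps 33% and 53%, so its fresh excess is higher, at 18.4%. In the neighbouring flask 57.1% of the charge has reacted, and the product excess is 30.7%.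

All runs stem from a simulated flask for substances that don't exist; noise was put on by code.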